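**Retrosynthetic overview**
1. The target comes from BBr3 demethylation of its pentadeca-O-methyl ether. The ring C hydroxyl comes from Baeyer–Villiger oxidation of a ring C aldehyde that earlier served as the SNAr activator.
2. Key disconnection: the dioxin ring (two C–O bonds) and the furan ring (one C–O bond) are cut together. This leads back to a trifluorobiaryl aldehyde (rings A–B–C, ring B oxygen masked as pivalate) and a catechol (rings D–H). In the forward direction the dioxin ring closes first and the furan ring second, in one flask.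
3. A–B–C piece: Pd direct arylation of 2,3,5-trifluorobenzaldehyde with a ring B bromide made from 2,6-dibromo-3,5-dimethoxybenzaldehyde (Ullmann with 3,5-dimethoxyphenol, Baeyer–Villiger, pivalate).
4. D–H piece: a C2-symmetric biphenyldiol (ortho-lithiation, oxidative dimerisation) is arylated twice with 2-bromo-3,5-dimethoxybenzaldehyde, then double Baeyer–Villiger, a desymmetrising Ullmann coupling with 2-iodo-1,3,5-trimethoxybenzene and IBX ortho-hydroxylation.
5. All eight benzene rings are bought as arenes; only the two oxygen heterocycles are built.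

Assumption: the SMILES has no stereocentre and no stereodescriptor, so the tetra-ortho-oxygenated E–F biaryl axis is taken as configurationally undefined and the route needs no stereocontrol.

Ring letters: A = terminal 3,5-dihydroxyphenoxy ring; B = outer dibenzofuran ring carrying ring A; C = central ring shared by furan and dioxin; D = outer dioxin ring; E and F = the biaryl rings (E sits on the ring D oxygen); G = ring between F and H; H = terminal 2,4,6-trihydroxyphenoxy ring.

**Route**

Step 1
Reactants: 1 3,5-dimethoxyphenol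
Product: 2 1,3-dimethoxy-5-(methoxymethoxy)benzene
Conditions: MOMCl, i-Pr2NEt, CH2Cl2, 0 → 25 °C
Reagents that add atoms: chloromethyl methyl ether, COCCl
Why: O-alkylation of the phenol (MOM protection); the OMOM group is the ortho-directing group needed in step 2.

Step 2
Reactants: 2 1,3-dimethoxy-5-(methoxymethoxy)benzene (2 equiv)
Product: 4 2,2'-bis(methoxymethoxy)-4,4',6,6'-tetramethoxy-1,1'-biphenyl, via aryllithium 3 (not isolated)
Conditions: n-BuLi, TMEDA, THF, 0 °C; then CuCl2, −78 → 25 °C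
Reagents that add atoms: none
Why: Directed ortho-metalation takes place at the carbon flanked by OMOM and OMe (OMOM is the stronger director), and oxidative homocoupling of the aryllithium by divalent copper (CuCl2) gives the E–F biaryl; no stereocentre is formed.

Step 3
Reactants: 4 2,2'-bis(methoxymethoxy)-4,4',6,6'-tetramethoxy-1,1'-biphenyl
Product: 5 4,4',6,6'-tetramethoxy-1,1'-biphenyl-2,2'-diol
Conditions: HCl (3 M), MeOH, 50 °C
Reagents that add atoms: none
Why: Acid-catalysed acetal cleavage (MOM removal) frees both phenols.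

Step 4
Reactants: 5 4,4',6,6'-tetramethoxy-1,1'-biphenyl-2,2'-diol, 6 2-bromo-3,5-dimethoxybenzaldehyde (2.3 equiv)
Product: 7 2,2'-[(4,4',6,6'-tetramethoxybiphenyl-2,2'-diyl)bis(oxy)]bis(3,5-dimethoxybenzaldehyde)
Conditions: CuI (20 mol %), N,N-dimethylglycine, Cs2CO3, dioxane, 100 °C
Reagents that add atoms: none
Why: Ullmann diaryl ether synthesis; the bromide of 6 is activated by its ortho formyl group, and arylating both phenols keeps the product C2-symmetric (the two aldehyde rings become rings D and G).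

Step 5
Reactants: 7 bis-aldehyde
Product: 9 2,2'-[(4,4',6,6'-tetramethoxybiphenyl-2,2'-diyl)bis(oxy)]bis(3,5-dimethoxyphenol), via bis-formate 8 (not isolated)
Conditions: mCPBA (3 equiv), CH2Cl2, 0 → 25 °C; then K2CO3 (cat.), MeOH, 25 °C
Reagents that add atoms: 3-chloroperoxybenzoic acid, OOC(=O)c1cccc(Cl)c1
Why: Baeyer–Villiger (Dakin-type) oxidation; the aryl group with an ortho aryloxy donor migrates, and the aryl formates are methanolysed to the phenols.

Step 6
Reactants: 9 bis-phenol (2 equiv, excess recovered), 10 2-iodo-1,3,5-trimethoxybenzene (1 equiv)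
Product: 11 mono(2,4,6-trimethoxyphenyl) ether of 9 (ring H on the ring G oxygen; the ring D phenol stays free)
Conditions: CuI, picolinic acid, K3PO4, DMSO, 100 °C
Reagents that add atoms: none
Why: Ullmann ether synthesis under hindered-substrate conditions; limiting iodide gives statistical mono-arylation of the symmetric bis-phenol (desymmetrisation).

Step 7
Reactants: 11 mono-phenol
Product: 13 catechol of rings D–H (3-aryloxy-4,6-dimethoxybenzene-1,2-diol; aryl = the E–F–G–H unit), via ortho-quinone 12 (not isolated)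
Conditions: IBX, DMF, 25 °C; then aq. Na2S2O4
Reagents that add atoms: 2-iodoxybenzoic acid (IBX), O=C1OI(=O)(O)c2ccccc12
Why: IBX ortho-oxygenation of a phenol delivers oxygen from pentavalent iodine to the only free ortho position; the ortho-quinone is reduced in the same flask to the catechol.

Step 8
Reactants: 14 3,5-dimethoxybenzaldehyde
Product: 15 2,6-dibromo-3,5-dimethoxybenzaldehyde
Conditions: Br2 (2.2 equiv), AcOH, 25 °C
Reagents that add atoms: bromine, BrBr
Why: Electrophilic aromatic bromination; each of the two positions next to the formyl group is ortho to one methoxy and para to the other, and the position between the two methoxy groups is the least reactive.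

Step 9
Reactants: 15 2,6-dibromo-3,5-dimethoxybenzaldehyde (1.5 equiv), 1 3,5-dimethoxyphenol
Product: 16 2-bromo-6-(3,5-dimethoxyphenoxy)-3,5-dimethoxybenzaldehyde
Conditions: CuI, N,N-dimethylglycine, Cs2CO3, dioxane, 90 °C
Reagents that add atoms: none
Why: Ullmann ether synthesis at a bromide ortho to CHO; the two bromides are equivalent, and the second is slower once the ring carries the aryloxy group, so mono-substitution dominates.

Step 10
Reactants: 16 bromo aldehyde
Product: 18 2-bromo-6-(3,5-dimethoxyphenoxy)-3,5-dimethoxyphenol, via aryl formate 17 (not isolated)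
Conditions: mCPBA, CH2Cl2, 25 °C; then K2CO3 (cat.), MeOH, 0 °C
Reagents that add atoms: 3-chloroperoxybenzoic acid, OOC(=O)c1cccc(Cl)c1
Why: Baeyer–Villiger oxidation (aryl migration assisted by the ortho aryloxy group) then formate methanolysis; this puts the future furan oxygen next to the bromine on ring B.

Step 11
Reactants: 18 bromophenol
Product: 19 2-bromo-6-(3,5-dimethoxyphenoxy)-3,5-dimethoxyphenyl pivalate
Conditions: PivCl, pyridine, DMAP (cat.), CH2Cl2, 0 → 25 °C
Reagents that add atoms: pivaloyl chloride, CC(C)(C)C(Cl)=O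
Why: O-acylation; the pivalate keeps the ring B oxygen silent through step 12 and through the dioxin-forming part of step 13.

Step 12
Reactants: 19 aryl bromide, 20 2,3,5-trifluorobenzaldehyde (2 equiv)
Product: 21 4-[3-(3,5-dimethoxyphenoxy)-4,6-dimethoxy-2-(pivaloyloxy)phenyl]-2,3,5-trifluorobenzaldehyde
Conditions: Pd(OAc)2 (5 mol %), SPhos (10 mol %), K2CO3, i-PrOAc, 80 °C
Reagents that add atoms: none
Why: Direct C–H arylation of a polyfluoroarene by concerted metalation–deprotonation (Fagnou type); the C–H of 20 flanked by two fluorines (C4) is the most acidic and reacts in preference to C6–H; no stereocentre is formed.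

Step 13 (key step)
Reactants: 21 trifluorobiaryl aldehyde (rings A–B–C), 13 catechol (rings D–H)
Product: 25 octacyclic aldehyde (per-O-methylated target skeleton with CHO in place of the ring C hydroxyl), via mono-ether 22 (not isolated), via dioxin pivalate 23 (not isolated), via free phenol 24 (not isolated)
Conditions: K2CO3 (5 equiv), degassed DMSO, 25 → 100 °C; then MeOH (10 equiv), 60 °C; then 135 °C (sealed), Ar
Reagents that add atoms: none
Why: Proposed new method: a one-flask triple SNAr in which the dioxin ring and then the furan ring close on the same benzaldehyde ring; mechanistic reasoning: only the fluorine ortho to CHO (C2–F of the benzaldehyde ring) is activated, so the catecholate can enter nowhere else, and the more acidic 2-OH of 13 (next to the aryloxy group, meta to both methoxy groups) is the one ionised by K2CO3 and attacks to give 22; the neighbouring phenoxide then displaces C3–F in a 6-membered closure to 23, and an ether formed through the other oxygen can equilibrate by Smiles rearrangement through the CHO-stabilised spiro Meisenheimer complex while only 22 can close without forcing the bulky aryloxy group against ring B; the pivalate keeps the ring B oxygen silent until the dioxin is closed, after which methanolysis releases phenoxide 24, which displaces the last fluorine (C5–F, ortho to the biaryl bond) in a 5-membered closure to the dibenzofuran; closest known reaction types: dibenzo-1,4-dioxin synthesis from catechols and activated ortho-difluoroarenes (double SNAr with Smiles equilibration) and base-mediated cyclisation of 2-fluoro-2'-hydroxybiaryls to dibenzofurans; no stereocentre is formed.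

Step 14
Reactants: 25 octacyclic aldehyde
Product: 27 pentadeca-O-methyl ether of the target (only the ring C hydroxyl free), via aryl formate 26 (not isolated)
Conditions: mCPBA (1.5 equiv), CH2Cl2, 0 → 25 °C; then K2CO3 (cat.), MeOH, 25 °C
Reagents that add atoms: 3-chloroperoxybenzoic acid, OOC(=O)c1cccc(Cl)c1
Why: Baeyer–Villiger oxidation of an aryl aldehyde with an ortho ring-ether oxygen (aryl migration), then formate methanolysis; the SNAr activating group thereby becomes the ring C hydroxyl.

Step 15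
Reactants: 27 pentadeca-O-methyl ether
Product: 28 CNP0192765.0 (target)
Conditions: BBr3 (60 equiv), CH2Cl2, −78 → 25 °C, Ar; then MeOH/H2O, 0 °C
Reagents that add atoms: none
Why: Lewis-acid O-demethylation of all fifteen aryl methyl ethers; diaryl ethers, the dibenzofuran and the dibenzodioxin are inert to BBr3, and there is no stereocentre to lose.

**Compound list**
1 | 3,5-dimethoxyphenol | COc1cc(O)cc(OC)c1 | starting material
2 | 1,3-dimethoxy-5-(methoxymethoxy)benzene | COCOc1cc(OC)cc(OC)c1 | intermediate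
3 | [2,4-dimethoxy-6-(methoxymethoxy)phenyl]lithium | [Li]c1c(OC)cc(OC)cc1OCOC | intermediate (not isolated)
4 | 2,2'-bis(methoxymethoxy)-4,4',6,6'-tetramethoxy-1,1'-biphenyl | COCOc1cc(OC)cc(OC)c1-c1c(OCOC)cc(OC)cc1OC | intermediate
5 | 4,4',6,6'-tetramethoxy-1,1'-biphenyl-2,2'-diol | COc1cc(O)c(-c2c(O)cc(OC)cc2OC)c(OC)c1 | intermediate
6 | 2-bromo-3,5-dimethoxybenzaldehyde | COc1cc(OC)c(Br)c(C=O)c1 | starting material
7 | 2,2'-[(4,4',6,6'-tetramethoxybiphenyl-2,2'-diyl)bis(oxy)]bis(3,5-dimethoxybenzaldehyde) | COc1cc(Oc2c(C=O)cc(OC)cc2OC)c(-c2c(Oc3c(C=O)cc(OC)cc3OC)cc(OC)cc2OC)c(OC)c1 | intermediate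
8 | bis-formate of 9 | COc1cc(Oc2c(OC=O)cc(OC)cc2OC)c(-c2c(Oc3c(OC=O)cc(OC)cc3OC)cc(OC)cc2OC)c(OC)c1 | intermediate (not isolated)
9 | 2,2'-[(4,4',6,6'-tetramethoxybiphenyl-2,2'-diyl)bis(oxy)]bis(3,5-dimethoxyphenol) | COc1cc(Oc2c(O)cc(OC)cc2OC)c(-c2c(Oc3c(O)cc(OC)cc3OC)cc(OC)cc2OC)c(OC)c1 | intermediate
10 | 2-iodo-1,3,5-trimethoxybenzene | COc1cc(OC)c(I)c(OC)c1 | starting material
11 | mono(2,4,6-trimethoxyphenyl) ether of 9 (rings D–H, ring D as phenol) | COc1cc(Oc2c(O)cc(OC)cc2OC)c(-c2c(Oc3c(Oc4c(OC)cc(OC)cc4OC)cc(OC)cc3OC)cc(OC)cc2OC)c(OC)c1 | intermediate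
12 | 3-aryloxy-4,6-dimethoxy-1,2-benzoquinone (ring D ortho-quinone) | COc1cc(OC2=C(OC)C=C(OC)C(=O)C2=O)c(-c2c(Oc3c(Oc4c(OC)cc(OC)cc4OC)cc(OC)cc3OC)cc(OC)cc2OC)c(OC)c1 | intermediate (not isolated)
13 | 3-aryloxy-4,6-dimethoxybenzene-1,2-diol (catechol of rings D–H) | COc1cc(Oc2c(O)c(O)c(OC)cc2OC)c(-c2c(Oc3c(Oc4c(OC)cc(OC)cc4OC)cc(OC)cc3OC)cc(OC)cc2OC)c(OC)c1 | intermediate
14 | 3,5-dimethoxybenzaldehyde | COc1cc(C=O)cc(OC)c1 | starting material
15 | 2,6-dibromo-3,5-dimethoxybenzaldehyde | COc1cc(OC)c(Br)c(C=O)c1Br | intermediate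
16 | 2-bromo-6-(3,5-dimethoxyphenoxy)-3,5-dimethoxybenzaldehyde | COc1cc(OC)cc(Oc2c(OC)cc(OC)c(Br)c2C=O)c1 | intermediate
17 | 2-bromo-6-(3,5-dimethoxyphenoxy)-3,5-dimethoxyphenyl formate | COc1cc(OC)cc(Oc2c(OC)cc(OC)c(Br)c2OC=O)c1 | intermediate (not isolated)
18 | 2-bromo-6-(3,5-dimethoxyphenoxy)-3,5-dimethoxyphenol | COc1cc(OC)cc(Oc2c(OC)cc(OC)c(Br)c2O)c1 | intermediate
19 | 2-bromo-6-(3,5-dimethoxyphenoxy)-3,5-dimethoxyphenyl pivalate | COc1cc(OC)cc(Oc2c(OC)cc(OC)c(Br)c2OC(=O)C(C)(C)C)c1 | intermediate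
20 | 2,3,5-trifluorobenzaldehyde | O=Cc1cc(F)cc(F)c1F | starting material
21 | 4-[3-(3,5-dimethoxyphenoxy)-4,6-dimethoxy-2-(pivaloyloxy)phenyl]-2,3,5-trifluorobenzaldehyde | O=Cc1cc(F)c(-c2c(OC)cc(OC)c(Oc3cc(OC)cc(OC)c3)c2OC(=O)C(C)(C)C)c(F)c1F | intermediate
22 | mono-ether (2-O of catechol 13 on C2 of the benzaldehyde ring of 21; 1-OH free) | O=Cc1cc(F)c(-c2c(OC)cc(OC)c(Oc3cc(OC)cc(OC)c3)c2OC(=O)C(C)(C)C)c(F)c1Oc3c(O)c(OC)cc(OC)c3Oc5cc(OC)cc(OC)c5-c5c(Oc6c(Oc7c(OC)cc(OC)cc7OC)cc(OC)cc6OC)cc(OC)cc5OC | intermediate (not isolated)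
23 | dioxin pivalate (dibenzodioxin closed; one C–F and the pivalate left) | O=Cc1cc(F)c(-c4c(OC)cc(OC)c(Oc5cc(OC)cc(OC)c5)c4OC(=O)C(C)(C)C)c2c1Oc3c(Oc5cc(OC)cc(OC)c5-c5c(Oc6c(Oc7c(OC)cc(OC)cc7OC)cc(OC)cc6OC)cc(OC)cc5OC)c(OC)cc(OC)c3O2 | intermediate (not isolated)
24 | free phenol from 23 (pivalate removed) | O=Cc1cc(F)c(-c4c(OC)cc(OC)c(Oc5cc(OC)cc(OC)c5)c4O)c2c1Oc3c(Oc5cc(OC)cc(OC)c5-c5c(Oc6c(Oc7c(OC)cc(OC)cc7OC)cc(OC)cc6OC)cc(OC)cc5OC)c(OC)cc(OC)c3O2 | intermediate (not isolated)
25 | octacyclic aldehyde (per-O-methyl target skeleton, CHO on ring C) | COc1cc(OC)cc(Oc2c(OC)cc(OC)c3c2oc2cc(C=O)c4c(c23)Oc2c(OC)cc(OC)c(Oc5cc(OC)cc(OC)c5-c5c(Oc6c(Oc7c(OC)cc(OC)cc7OC)cc(OC)cc6OC)cc(OC)cc5OC)c2O4)c1 | intermediate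
26 | ring C aryl formate of 27 | COc1cc(OC)cc(Oc2c(OC)cc(OC)c3c2oc2cc(OC=O)c4c(c23)Oc2c(OC)cc(OC)c(Oc5cc(OC)cc(OC)c5-c5c(Oc6c(Oc7c(OC)cc(OC)cc7OC)cc(OC)cc6OC)cc(OC)cc5OC)c2O4)c1 | intermediate (not isolated)
27 | pentadeca-O-methyl ether of the target (ring C hydroxyl free) | COc1cc(OC)cc(Oc2c(OC)cc(OC)c3c2oc2cc(O)c4c(c23)Oc2c(OC)cc(OC)c(Oc5cc(OC)cc(OC)c5-c5c(Oc6c(Oc7c(OC)cc(OC)cc7OC)cc(OC)cc6OC)cc(OC)cc5OC)c2O4)c1 | intermediate
28 | CNP0192765.0 | Oc1cc(O)cc(Oc2c(O)cc(O)c3c2oc2cc(O)c4c(c23)Oc2c(O)cc(O)c(Oc3cc(O)cc(O)c3-c3c(O)cc(O)cc3Oc3c(O)cc(O)cc3Oc3c(O)cc(O)cc3O)c2O4)c1 | target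

**Totals**
Total step count: 15. Longest linear sequence: 10 steps (steps 1–7, then 13, 14, 15).

**Three steps most likely to fail**

Step 13. The risks are the orientation of the dioxin (which catechol oxygen enters first), early loss of the pivalate, and a slow final displacement of an unactivated fluoride. The fallback sets out from 11 and 21 and returns at 22, fixing the orientation by construction and closing the two rings in separate operations. Phenol 11 is ortho-formylated (MgCl2, Et3N, paraformaldehyde, MeCN, 80 °C) at its only free ortho position to give the 2-hydroxy-3-aryloxy-4,6-dimethoxybenzaldehyde F1, whose single hydroxyl is the one next to the aryloxy group. SNAr of F1 with 21 (K2CO3, DMSO, 80 °C) gives the dialdehyde ether F2. Baeyer–Villiger oxidation with one equivalent of mCPBA at 0 °C takes only the electron-rich ring D aldehyde (three oxygen donors ortho and para; the aldehyde on the difluorinated ring migrates poorly) and gives the aryl formate F3. HCl in MeOH, which leaves the pivalate intact, then frees the second hydroxyl to give 22. This is cyclised to 23 with K2CO3 in DMSO, isolated, and taken through pivalate methanolysis and furan closure to 25.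

Step 12. The bromide is di-ortho-substituted and electron-rich, a second C–H (C6 of 20) could compete, and 20 carries an SNAr-labile fluorine. The fallback sets out from 20 and 19 and returns at 21, replacing C–H activation by a preformed organometallic. Zincation of 20 with TMPZnCl·LiCl (THF, 25 °C; this base tolerates aldehydes) at the C–H between the two fluorines gives (2,3,6-trifluoro-4-formylphenyl)zinc chloride F4. Negishi coupling of F4 with 19 (Pd(OAc)2, SPhos, THF, 50 °C) gives 21.

Step 15. Fifteen ethers must be cleaved and the free polyphenol is air-sensitive and hard to purify. The fallback sets out from 27 and returns at 28 through an isolable protected form. After BBr3 cleavage the crude product is peracetylated without purification (Ac2O, pyridine, DMAP) to the hexadecaacetate F5, which is stable and can be purified on silica. Mild deacetylation (NaOMe cat., MeOH, Ar, 0 °C, then acidic resin) gives 28.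

**Further compounds**
F1 | step 13 | 2-hydroxy-3-aryloxy-4,6-dimethoxybenzaldehyde (ring D salicylaldehyde of rings D–H) | COc1cc(Oc2c(O)c(C=O)c(OC)cc2OC)c(-c2c(Oc3c(Oc4c(OC)cc(OC)cc4OC)cc(OC)cc3OC)cc(OC)cc2OC)c(OC)c1
F2 | step 13 | dialdehyde ether (F1 oxygen on C2 of the benzaldehyde ring of 21) | O=Cc1cc(F)c(-c2c(OC)cc(OC)c(Oc3cc(OC)cc(OC)c3)c2OC(=O)C(C)(C)C)c(F)c1Oc3c(C=O)c(OC)cc(OC)c3Oc5cc(OC)cc(OC)c5-c5c(Oc6c(Oc7c(OC)cc(OC)cc7OC)cc(OC)cc6OC)cc(OC)cc5OC
F3 | step 13 | aryl formate of 22 | O=Cc1cc(F)c(-c2c(OC)cc(OC)c(Oc3cc(OC)cc(OC)c3)c2OC(=O)C(C)(C)C)c(F)c1Oc3c(OC=O)c(OC)cc(OC)c3Oc5cc(OC)cc(OC)c5-c5c(Oc6c(Oc7c(OC)cc(OC)cc7OC)cc(OC)cc6OC)cc(OC)cc5OC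
F4 | step 12 | (2,3,6-trifluoro-4-formylphenyl)zinc chloride | O=Cc1cc(F)c([Zn]Cl)c(F)c1F
F5 | step 15 | hexadecaacetate of 28 | CC(=O)Oc1cc(OC(C)=O)cc(Oc2c(OC(C)=O)cc(OC(C)=O)c3c2oc2cc(OC(C)=O)c4c(c23)Oc2c(OC(C)=O)cc(OC(C)=O)c(Oc3cc(OC(C)=O)cc(OC(C)=O)c3-c3c(OC(C)=O)cc(OC(C)=O)cc3Oc3c(OC(C)=O)cc(OC(C)=O)cc3Oc3c(OC(C)=O)cc(OC(C)=O)cc3OC(C)=O)c2O4)c1
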